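## Retrosynthetic overview

- The trans-13,14-epoxy aldehyde comes from a (13R,14S)-13,14,15-triol by primary sulfonylation and Payne rearrangement; C14 is bought as an (S)-glycerate and C13 is set by chelation-controlled MeMgBr addition to the derived ketone.
- Ring A functionality (3α-OAc, 4α-Me, 4β-CO2Me) comes from a cycloadduct by oxidation to the β-keto ester, α-face C-methylation, conjugate reduction and axial-selective ketone reduction.
- Key step: an intramolecular Diels–Alder reaction of an (E)-enoate with a 1-silyloxy-4-methyl-1,3-diene closes ring A and ring B together (bonds C5–C10 and C3–C4); the C9 centre directs C5 and C10.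
- The triene comes from (R)-limonene, whose C4 becomes C9: allylic lithiation/allylation of the isopropenyl group, then ozonolysis/Criegee rearrangement of the ring to an aldehyde arm (C10–C1) and an acetate arm (C11–C12).
- Remaining carbons: formaldehyde (C20), a Wittig reagent (C2, C3), the glycerate (C13–C15), MeMgBr (C16), methyl acrylate (C4, C19) and MeI (C18).

Assumption: C-labels in the comments use labdane numbering of the target; (R)-limonene, allyl bromide and methyl (4S)-2,2-dimethyl-1,3-dioxolane-4-carboxylate are taken as catalogue chemicals.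

## Route

Step 1
Reactants: 1 (R)-(+)-limonene; 2 allyl bromide
Product: 4 (4R)-4-(hexa-1,5-dien-2-yl)-1-methylcyclohex-1-ene, via allyllithium 3 (not isolated)
Conditions: n-BuLi, TMEDA, hexane, 25 °C, 18 h; then 2, THF, −78 → 0 °C
Reagents that add atoms: none
Why: Allylic metalation of limonene occurs at the isopropenyl methyl group and the symmetrical 2-substituted allyllithium is alkylated (SN2) by allyl bromide; the stereocentre (future C9) is untouched.

Step 2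
Reactants: 4 (4R)-4-(hexa-1,5-dien-2-yl)-1-methylcyclohex-1-ene
Product: 6 (3R)-3-(hexa-1,5-dien-2-yl)-5-oxopentyl acetate, via methoxy hydroperoxide 5 (not isolated)
Conditions: O3 (1.0 equiv, Sudan red 7B end-point), NaHCO3, CH2Cl2/MeOH 4:1, −78 °C; then Ac2O, Et3N, DMAP (cat.), 0 → 40 °C
Reagents that add atoms: ozone, O=[O+][O-]
Why: Ozonolysis is fastest at the trisubstituted ring alkene and methanol traps the ketone oxide; Criegee rearrangement of the acylated tertiary hydroperoxide then migrates the primary ring carbon to oxygen, giving the C12 acetate (old C1 and its methyl become the acetyl group) and the C1 aldehyde.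

Step 3
Reactants: 6 (3R)-3-(hexa-1,5-dien-2-yl)-5-oxopentyl acetate
Product: 7 (3S)-4-formyl-3-(hexa-1,5-dien-2-yl)pent-4-en-1-yl acetate
Conditions: 37% aq. CH2O, pyrrolidine (10 mol%), propanoic acid (10 mol%), i-PrOH, 45 °C
Reagents that add atoms: formaldehyde, C=O
Why: Amine-catalysed Mannich condensation/elimination (aldehyde α-methylenation) installs the future C20 carbon at C10; the β-stereocentre is not enolisable (descriptor changes only by CIP priority).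

Step 4
Reactants: 7 (3S)-4-formyl-3-(hexa-1,5-dien-2-yl)pent-4-en-1-yl acetate
Product: 8 (3R,4RS)-3-(hexa-1,5-dien-2-yl)-4-methyl-5-oxopentyl acetate
Conditions: Hantzsch ester (1.1 equiv), dibenzylammonium trifluoroacetate (10 mol%), THF, 25 °C
Reagents that add atoms: none
Why: Iminium-catalysed transfer hydrogenation reduces only the enal C=C (isolated alkenes and the acetate are inert); the new C10 centre is formed unselectively and is erased in step 13.

Step 5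
Reactants: 8 (3R,4RS)-3-(hexa-1,5-dien-2-yl)-4-methyl-5-oxopentyl acetate
Product: 9 (3R,4RS,5Z)-6-(1,3-dioxolan-2-yl)-3-(hexa-1,5-dien-2-yl)-4-methylhex-5-en-1-yl acetate
Conditions: (1,3-dioxolan-2-ylmethyl)triphenylphosphonium bromide, KOt-Bu, THF, 0 °C; then 8, −78 → 25 °C
Reagents that add atoms: (1,3-dioxolan-2-ylmethyl)triphenylphosphonium bromide, [Br-].C1COC(O1)C[P+](c1ccccc1)(c1ccccc1)c1ccccc1
Why: Wittig olefination adds C2 and C3 as a masked enal that survives the organometallic steps; the mainly Z alkene geometry is irrelevant because this bond becomes the diene σ-bond.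

Step 6
Reactants: 9 (3R,4RS,5Z)-6-(1,3-dioxolan-2-yl)-3-(hexa-1,5-dien-2-yl)-4-methylhex-5-en-1-yl acetate
Product: 10 (3R,4RS,5Z)-6-(1,3-dioxolan-2-yl)-3-(hexa-1,5-dien-2-yl)-4-methylhex-5-en-1-ol
Conditions: K2CO3 (0.2 equiv), MeOH, 25 °C
Reagents that add atoms: none
Why: Base-catalysed transesterification (Zemplén-type methanolysis) frees the C12 alcohol without touching the acetal or alkenes.

Step 7
Reactants: 10 (3R,4RS,5Z)-6-(1,3-dioxolan-2-yl)-3-(hexa-1,5-dien-2-yl)-4-methylhex-5-en-1-ol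
Product: 11 2-[(1Z,3RS,4R)-4-(hexa-1,5-dien-2-yl)-6-iodo-3-methylhex-1-en-1-yl]-1,3-dioxolane
Conditions: PPh3, I2, imidazole, CH2Cl2, 0 °C
Reagents that add atoms: iodine, II
Why: Appel iodination of the unhindered primary alcohol under imidazole buffering, which protects the allylic acetal.

Step 8
Reactants: 12 methyl (4S)-2,2-dimethyl-1,3-dioxolane-4-carboxylate
Product: 13 (4S)-N-methoxy-N,2,2-trimethyl-1,3-dioxolane-4-carboxamide
Conditions: MeNH(OMe)·HCl, i-PrMgCl, THF, −20 °C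
Reagents that add atoms: N,O-dimethylhydroxylamine hydrochloride, CNOC.Cl
Why: Direct aminolysis of the ester by the magnesium amide gives the Weinreb amide at low temperature without epimerising the α-alkoxy centre (future C14).

Step 9
Reactants: 11 2-[(1Z,3RS,4R)-4-(hexa-1,5-dien-2-yl)-6-iodo-3-methylhex-1-en-1-yl]-1,3-dioxolane; 13 (4S)-N-methoxy-N,2,2-trimethyl-1,3-dioxolane-4-carboxamide
Product: 15 (4R,5RS,6Z)-7-(1,3-dioxolan-2-yl)-1-[(4S)-2,2-dimethyl-1,3-dioxolan-4-yl]-4-(hexa-1,5-dien-2-yl)-5-methylhept-6-en-1-one, via alkyllithium 14 (not isolated)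
Conditions: t-BuLi (2.1 equiv), Et2O/pentane, −78 °C; then 13, −78 → −40 °C; aq. NH4Cl
Reagents that add atoms: none
Why: Iodine–lithium exchange followed by Weinreb ketone synthesis forms the C12–C13 bond; the chelated tetrahedral intermediate prevents over-addition and −78 °C suppresses 5-exo cyclisation of the alkyllithium.

Step 10
Reactants: 15 (4R,5RS,6Z)-7-(1,3-dioxolan-2-yl)-1-[(4S)-2,2-dimethyl-1,3-dioxolan-4-yl]-4-(hexa-1,5-dien-2-yl)-5-methylhept-6-en-1-one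
Product: 16 (2R,5R,6RS,7Z)-8-(1,3-dioxolan-2-yl)-2-[(4S)-2,2-dimethyl-1,3-dioxolan-4-yl]-5-(hexa-1,5-dien-2-yl)-6-methyloct-7-en-2-ol
Conditions: MeMgBr (2 equiv), CH2Cl2/Et2O, −78 °C; aq. NH4Cl
Reagents that add atoms: methylmagnesium bromide, C[Mg]Br
Why: Cram-chelate-controlled Grignard addition: magnesium bridges the ketone oxygen and the α-oxygen of the dioxolane, and methyl attacks the face opposite the C15 methylene, setting C13 as R (O13/O14 anti along the C12–C15 chain).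

Step 11
Reactants: 16 (2R,5R,6RS,7Z)-8-(1,3-dioxolan-2-yl)-2-[(4S)-2,2-dimethyl-1,3-dioxolan-4-yl]-5-(hexa-1,5-dien-2-yl)-6-methyloct-7-en-2-ol
Product: 17 (2E,4RS,5R)-5-{(3R)-3-[(4S)-2,2-dimethyl-1,3-dioxolan-4-yl]-3-hydroxybutyl}-4-methyl-6-methylidenedeca-2,9-dienal
Conditions: PPTS (0.1 equiv), acetone/H2O 20:1, 25 °C
Reagents that add atoms: water, O
Why: The allylic acetal hydrolyses through a conjugated oxocarbenium ion far faster than the acetonide, which acetone as solvent also preserves; the enal equilibrates to E.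

Step 12
Reactants: 17 (2E,4RS,5R)-5-{(3R)-3-[(4S)-2,2-dimethyl-1,3-dioxolan-4-yl]-3-hydroxybutyl}-4-methyl-6-methylidenedeca-2,9-dienal
Product: 18 methyl (2E,7R,8RS,9E)-7-{(3R)-3-[(4S)-2,2-dimethyl-1,3-dioxolan-4-yl]-3-hydroxybutyl}-8-methyl-6-methylidene-11-oxoundeca-2,9-dienoate
Conditions: methyl acrylate (10 equiv), second-generation Hoveyda–Grubbs catalyst (H2IMes)Cl2Ru(=CH-C6H4-2-O-i-Pr) (5 mol%), CH2Cl2, 40 °C
Reagents that add atoms: methyl acrylate, C=CC(=O)OC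
Why: Olefin cross-metathesis engages only the monosubstituted terminal alkene (the 1,1-disubstituted alkene and the branched enal are unreactive) and gives the E-enoate, adding C4 and C19.

Step 13
Reactants: 18 methyl (2E,7R,8RS,9E)-7-{(3R)-3-[(4S)-2,2-dimethyl-1,3-dioxolan-4-yl]-3-hydroxybutyl}-8-methyl-6-methylidene-11-oxoundeca-2,9-dienoate
Product: 19 methyl (2E,7S,8E,10E)-7-{(3R)-3-[(4S)-2,2-dimethyl-1,3-dioxolan-4-yl]-3-[(triethylsilyl)oxy]butyl}-8-methyl-6-methylidene-11-[(triethylsilyl)oxy]undeca-2,8,10-trienoate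
Conditions: Et3SiOTf (2.5 equiv), Et3N (4 equiv), CH2Cl2, −78 → 0 °C
Reagents that add atoms: triethylsilyl trifluoromethanesulfonate, CC[Si](CC)(CC)OS(=O)(=O)C(F)(F)F
Why: Vinylogous (γ) soft enolisation of the O-silylated enal gives the 1-silyloxy diene and caps the tertiary alcohol; the branched C9 substituent takes the outside position at C10 (methyl inside), and the C10 epimer mixture converges here.

Step 14
Reactants: 19 methyl (2E,7S,8E,10E)-7-{(3R)-3-[(4S)-2,2-dimethyl-1,3-dioxolan-4-yl]-3-[(triethylsilyl)oxy]butyl}-8-methyl-6-methylidene-11-[(triethylsilyl)oxy]undeca-2,8,10-trienoate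
Product: 21 methyl (1S,2R,4aS,5S,8aS)-5-{(3R)-3-[(4S)-2,2-dimethyl-1,3-dioxolan-4-yl]-3-hydroxybutyl}-2-hydroxy-4a-methyl-6-methylidene-1,2,4a,5,6,7,8,8a-octahydronaphthalene-1-carboxylate, via bis-silyl cycloadduct 20 (not isolated)
Conditions: toluene (0.01 M), BHT (cat.), 130 °C, sealed tube; then Bu4NF, AcOH, THF, 0 → 25 °C
Reagents that add atoms: none
Why: Intramolecular Diels–Alder reaction in the ester-endo/tether-exo chair transition state gives the trans ring fusion (5α-H, 10β-Me) with the C11 chain pseudo-equatorial on the forming ring B, so the limonene-derived C9 centre fixes C5 and C10; the C3 and C4 configurations are erased in steps 15–16.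

Step 15
Reactants: 21 methyl (1S,2R,4aS,5S,8aS)-5-{(3R)-3-[(4S)-2,2-dimethyl-1,3-dioxolan-4-yl]-3-hydroxybutyl}-2-hydroxy-4a-methyl-6-methylidene-1,2,4a,5,6,7,8,8a-octahydronaphthalene-1-carboxylate
Product: 22 methyl (4aS,5S,8aS)-5-{(3R)-3-[(4S)-2,2-dimethyl-1,3-dioxolan-4-yl]-3-hydroxybutyl}-4a-methyl-6-methylidene-2-oxo-1,2,4a,5,6,7,8,8a-octahydronaphthalene-1-carboxylate
Conditions: Dess–Martin periodinane, NaHCO3, CH2Cl2, 25 °C
Reagents that add atoms: none
Why: Hypervalent-iodine oxidation of the allylic secondary alcohol gives the enolisable β-keto ester (C4 epimers and enol) while the tertiary alcohol is inert.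

Step 16
Reactants: 22 methyl (4aS,5S,8aS)-5-{(3R)-3-[(4S)-2,2-dimethyl-1,3-dioxolan-4-yl]-3-hydroxybutyl}-4a-methyl-6-methylidene-2-oxo-1,2,4a,5,6,7,8,8a-octahydronaphthalene-1-carboxylate
Product: 23 methyl (1R,4aR,5S,8aR)-5-{(3R)-3-[(4S)-2,2-dimethyl-1,3-dioxolan-4-yl]-3-hydroxybutyl}-1,4a-dimethyl-6-methylidene-2-oxo-1,2,4a,5,6,7,8,8a-octahydronaphthalene-1-carboxylate
Conditions: K2CO3, MeI, acetone, 40 °C
Reagents that add atoms: iodomethane, CI
Why: C-alkylation of the β-keto ester enolate occurs on the α-face, away from the axial C10 methyl, giving 4α-Me and 4β-CO2Me.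

Step 17
Reactants: 23 methyl (1R,4aR,5S,8aR)-5-{(3R)-3-[(4S)-2,2-dimethyl-1,3-dioxolan-4-yl]-3-hydroxybutyl}-1,4a-dimethyl-6-methylidene-2-oxo-1,2,4a,5,6,7,8,8a-octahydronaphthalene-1-carboxylate
Product: 24 methyl (1R,4aR,5S,8aR)-5-{(3R)-3-[(4S)-2,2-dimethyl-1,3-dioxolan-4-yl]-3-hydroxybutyl}-1,4a-dimethyl-6-methylidene-2-oxodecahydronaphthalene-1-carboxylate
Conditions: [(Ph3P)CuH]6 (0.3 equiv), H2O (5 equiv), benzene/THF, 25 °C
Reagents that add atoms: none
Why: Conjugate reduction with Stryker's monovalent copper hydride saturates only the enone C1=C2 and leaves the isolated exocyclic 8(17)-alkene, which hydrogenation would not spare.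

Step 18
Reactants: 24 methyl (1R,4aR,5S,8aR)-5-{(3R)-3-[(4S)-2,2-dimethyl-1,3-dioxolan-4-yl]-3-hydroxybutyl}-1,4a-dimethyl-6-methylidene-2-oxodecahydronaphthalene-1-carboxylate
Product: 25 methyl (1R,2R,4aR,5S,8aR)-5-{(3R)-3-[(4S)-2,2-dimethyl-1,3-dioxolan-4-yl]-3-hydroxybutyl}-2-hydroxy-1,4a-dimethyl-6-methylidenedecahydronaphthalene-1-carboxylate
Conditions: K[(s-Bu)3BH] (3 equiv), THF, −78 → −40 °C; aq. NH4Cl
Reagents that add atoms: none
Why: The bulky trialkylborohydride (K-Selectride) attacks the hindered 3-ketone equatorially, giving the axial 3α-alcohol; the neopentyl ester is untouched.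

Step 19
Reactants: 25 methyl (1R,2R,4aR,5S,8aR)-5-{(3R)-3-[(4S)-2,2-dimethyl-1,3-dioxolan-4-yl]-3-hydroxybutyl}-2-hydroxy-1,4a-dimethyl-6-methylidenedecahydronaphthalene-1-carboxylate
Product: 26 methyl (1R,2R,4aR,5S,8aR)-2-hydroxy-1,4a-dimethyl-6-methylidene-5-[(3R,4S)-3,4,5-trihydroxy-3-methylpentyl]decahydronaphthalene-1-carboxylate
Conditions: AcOH/H2O/THF 3:1:1, 40 °C
Reagents that add atoms: none
Why: Mild acid-catalysed acetonide hydrolysis, too weak to isomerise the exocyclic alkene, reveals the 13,14,15-triol.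

Step 20
Reactants: 26 methyl (1R,2R,4aR,5S,8aR)-2-hydroxy-1,4a-dimethyl-6-methylidene-5-[(3R,4S)-3,4,5-trihydroxy-3-methylpentyl]decahydronaphthalene-1-carboxylate
Product: 29 methyl (1R,2R,4aR,5S,8aR)-2-hydroxy-5-{2-[(2R,3R)-3-(hydroxymethyl)-2-methyloxiran-2-yl]ethyl}-1,4a-dimethyl-6-methylidenedecahydronaphthalene-1-carboxylate, via primary tosylate 27 (not isolated), via terminal epoxide 28 (not isolated)
Conditions: TsCl (1.05 equiv), Bu2SnO (5 mol%), Et3N, CH2Cl2, 0 °C; then K2CO3, MeOH, 0 → 25 °C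
Reagents that add atoms: none
Why: Stannylene-catalysed sulfonylation selects the primary 15-OH, base closes the 14,15-epoxide with retention at C14, and Payne rearrangement (O13 attacks C14 with inversion) gives the more substituted trans-13,14-epoxide with the target configuration.

Step 21
Reactants: 29 methyl (1R,2R,4aR,5S,8aR)-2-hydroxy-5-{2-[(2R,3R)-3-(hydroxymethyl)-2-methyloxiran-2-yl]ethyl}-1,4a-dimethyl-6-methylidenedecahydronaphthalene-1-carboxylate
Product: 30 methyl (1R,2R,4aR,5S,8aR)-5-{2-[(2R,3S)-3-formyl-2-methyloxiran-2-yl]ethyl}-2-hydroxy-1,4a-dimethyl-6-methylidenedecahydronaphthalene-1-carboxylate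
Conditions: TEMPO (10 mol%), PhI(OAc)2 (1.2 equiv), CH2Cl2, 25 °C
Reagents that add atoms: none
Why: The oxoammonium (TEMPO) oxidation is selective for the primary alcohol over the hindered axial 3α-OH and stops at the epoxy aldehyde without epimerising C14.

Step 22
Reactants: 30 methyl (1R,2R,4aR,5S,8aR)-5-{2-[(2R,3S)-3-formyl-2-methyloxiran-2-yl]ethyl}-2-hydroxy-1,4a-dimethyl-6-methylidenedecahydronaphthalene-1-carboxylate
Product: 31 methyl (1R,2R,4aR,5S,8aR)-2-acetoxy-5-{2-[(2R,3S)-3-formyl-2-methyloxiran-2-yl]ethyl}-1,4a-dimethyl-6-methylidenedecahydronaphthalene-1-carboxylate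
Conditions: Ac2O, DMAP, pyridine, CH2Cl2, 25 °C
Reagents that add atoms: acetic anhydride, CC(=O)OC(C)=O
Why: DMAP-catalysed acylation of the only remaining hydroxyl gives the target; the epoxy aldehyde has no enolisable α-hydrogen.

## Compound list

1 | (R)-(+)-limonene, (4R)-1-methyl-4-(prop-1-en-2-yl)cyclohex-1-ene | CC1=CC[C@@H](CC1)C(C)=C | starting material
2 | allyl bromide | C=CCBr | starting material
3 | {2-[(1R)-4-methylcyclohex-3-en-1-yl]prop-2-en-1-yl}lithium | CC1=CC[C@@H](CC1)C(=C)C[Li] | intermediate (not isolated)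
4 | (4R)-4-(hexa-1,5-dien-2-yl)-1-methylcyclohex-1-ene | CC1=CC[C@@H](CC1)C(=C)CCC=C | intermediate
5 | (3R)-3-(hexa-1,5-dien-2-yl)-6-hydroperoxy-6-methoxyheptanal (C6 epimers) | O=CC[C@@H](CCC(C)(OC)OO)C(=C)CCC=C | intermediate (not isolated)
6 | (3R)-3-(hexa-1,5-dien-2-yl)-5-oxopentyl acetate | O=CC[C@@H](CCOC(C)=O)C(=C)CCC=C | intermediate
7 | (3S)-4-formyl-3-(hexa-1,5-dien-2-yl)pent-4-en-1-yl acetate | O=CC(=C)[C@@H](CCOC(C)=O)C(=C)CCC=C | intermediate
8 | (3R,4RS)-3-(hexa-1,5-dien-2-yl)-4-methyl-5-oxopentyl acetate | O=CC(C)[C@@H](CCOC(C)=O)C(=C)CCC=C | intermediate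
9 | (3R,4RS,5Z)-6-(1,3-dioxolan-2-yl)-3-(hexa-1,5-dien-2-yl)-4-methylhex-5-en-1-yl acetate | C1(OCCO1)/C=C\C(C)[C@@H](CCOC(C)=O)C(=C)CCC=C | intermediate
10 | (3R,4RS,5Z)-6-(1,3-dioxolan-2-yl)-3-(hexa-1,5-dien-2-yl)-4-methylhex-5-en-1-ol | C1(OCCO1)/C=C\C(C)[C@@H](CCO)C(=C)CCC=C | intermediate
11 | 2-[(1Z,3RS,4R)-4-(hexa-1,5-dien-2-yl)-6-iodo-3-methylhex-1-en-1-yl]-1,3-dioxolane | C1(OCCO1)/C=C\C(C)[C@@H](CCI)C(=C)CCC=C | intermediate
12 | methyl (4S)-2,2-dimethyl-1,3-dioxolane-4-carboxylate | COC(=O)[C@@H]1COC(C)(C)O1 | starting material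
13 | (4S)-N-methoxy-N,2,2-trimethyl-1,3-dioxolane-4-carboxamide | CON(C)C(=O)[C@@H]1COC(C)(C)O1 | intermediate
14 | [(3R,4RS,5Z)-6-(1,3-dioxolan-2-yl)-3-(hexa-1,5-dien-2-yl)-4-methylhex-5-en-1-yl]lithium | C1(OCCO1)/C=C\C(C)[C@@H](CC[Li])C(=C)CCC=C | intermediate (not isolated)
15 | (4R,5RS,6Z)-7-(1,3-dioxolan-2-yl)-1-[(4S)-2,2-dimethyl-1,3-dioxolan-4-yl]-4-(hexa-1,5-dien-2-yl)-5-methylhept-6-en-1-one | C1(OCCO1)/C=C\C(C)[C@@H](CCC(=O)[C@@H]2COC(C)(C)O2)C(=C)CCC=C | intermediate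
16 | (2R,5R,6RS,7Z)-8-(1,3-dioxolan-2-yl)-2-[(4S)-2,2-dimethyl-1,3-dioxolan-4-yl]-5-(hexa-1,5-dien-2-yl)-6-methyloct-7-en-2-ol | C1(OCCO1)/C=C\C(C)[C@@H](CC[C@@](C)(O)[C@@H]2COC(C)(C)O2)C(=C)CCC=C | intermediate
17 | (2E,4RS,5R)-5-{(3R)-3-[(4S)-2,2-dimethyl-1,3-dioxolan-4-yl]-3-hydroxybutyl}-4-methyl-6-methylidenedeca-2,9-dienal | O=C/C=C/C(C)[C@@H](CC[C@@](C)(O)[C@@H]1COC(C)(C)O1)C(=C)CCC=C | intermediate
18 | methyl (2E,7R,8RS,9E)-7-{(3R)-3-[(4S)-2,2-dimethyl-1,3-dioxolan-4-yl]-3-hydroxybutyl}-8-methyl-6-methylidene-11-oxoundeca-2,9-dienoate | O=C/C=C/C(C)[C@@H](CC[C@@](C)(O)[C@@H]1COC(C)(C)O1)C(=C)CC/C=C/C(=O)OC | intermediate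
19 | methyl (2E,7S,8E,10E)-7-{(3R)-3-[(4S)-2,2-dimethyl-1,3-dioxolan-4-yl]-3-[(triethylsilyl)oxy]butyl}-8-methyl-6-methylidene-11-[(triethylsilyl)oxy]undeca-2,8,10-trienoate | CC[Si](CC)(CC)O/C=C/C=C(\C)[C@@H](CC[C@@](C)(O[Si](CC)(CC)CC)[C@@H]1COC(C)(C)O1)C(=C)CC/C=C/C(=O)OC | intermediate
20 | methyl (1S,2R,4aS,5S,8aS)-5-{(3R)-3-[(4S)-2,2-dimethyl-1,3-dioxolan-4-yl]-3-[(triethylsilyl)oxy]butyl}-4a-methyl-6-methylidene-2-[(triethylsilyl)oxy]-1,2,4a,5,6,7,8,8a-octahydronaphthalene-1-carboxylate | C=C1CC[C@@H]2[C@](C)(C=C[C@@H](O[Si](CC)(CC)CC)[C@H]2C(=O)OC)[C@H]1CC[C@@](C)(O[Si](CC)(CC)CC)[C@@H]1COC(C)(C)O1 | intermediate (not isolated)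
21 | methyl (1S,2R,4aS,5S,8aS)-5-{(3R)-3-[(4S)-2,2-dimethyl-1,3-dioxolan-4-yl]-3-hydroxybutyl}-2-hydroxy-4a-methyl-6-methylidene-1,2,4a,5,6,7,8,8a-octahydronaphthalene-1-carboxylate | C=C1CC[C@@H]2[C@](C)(C=C[C@@H](O)[C@H]2C(=O)OC)[C@H]1CC[C@@](C)(O)[C@@H]1COC(C)(C)O1 | intermediate
22 | methyl (4aS,5S,8aS)-5-{(3R)-3-[(4S)-2,2-dimethyl-1,3-dioxolan-4-yl]-3-hydroxybutyl}-4a-methyl-6-methylidene-2-oxo-1,2,4a,5,6,7,8,8a-octahydronaphthalene-1-carboxylate (C1 epimers and enol) | C=C1CC[C@@H]2[C@](C)(C=CC(=O)C2C(=O)OC)[C@H]1CC[C@@](C)(O)[C@@H]1COC(C)(C)O1 | intermediate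
23 | methyl (1R,4aR,5S,8aR)-5-{(3R)-3-[(4S)-2,2-dimethyl-1,3-dioxolan-4-yl]-3-hydroxybutyl}-1,4a-dimethyl-6-methylidene-2-oxo-1,2,4a,5,6,7,8,8a-octahydronaphthalene-1-carboxylate | C=C1CC[C@@H]2[C@](C)(C=CC(=O)[C@]2(C)C(=O)OC)[C@H]1CC[C@@](C)(O)[C@@H]1COC(C)(C)O1 | intermediate
24 | methyl (1R,4aR,5S,8aR)-5-{(3R)-3-[(4S)-2,2-dimethyl-1,3-dioxolan-4-yl]-3-hydroxybutyl}-1,4a-dimethyl-6-methylidene-2-oxodecahydronaphthalene-1-carboxylate | C=C1CC[C@@H]2[C@](C)(CCC(=O)[C@]2(C)C(=O)OC)[C@H]1CC[C@@](C)(O)[C@@H]1COC(C)(C)O1 | intermediate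
25 | methyl (1R,2R,4aR,5S,8aR)-5-{(3R)-3-[(4S)-2,2-dimethyl-1,3-dioxolan-4-yl]-3-hydroxybutyl}-2-hydroxy-1,4a-dimethyl-6-methylidenedecahydronaphthalene-1-carboxylate | C=C1CC[C@@H]2[C@](C)(CC[C@@H](O)[C@]2(C)C(=O)OC)[C@H]1CC[C@@](C)(O)[C@@H]1COC(C)(C)O1 | intermediate
26 | methyl (1R,2R,4aR,5S,8aR)-2-hydroxy-1,4a-dimethyl-6-methylidene-5-[(3R,4S)-3,4,5-trihydroxy-3-methylpentyl]decahydronaphthalene-1-carboxylate | C=C1CC[C@@H]2[C@](C)(CC[C@@H](O)[C@]2(C)C(=O)OC)[C@H]1CC[C@@](C)(O)[C@@H](O)CO | intermediate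
27 | methyl (1R,2R,4aR,5S,8aR)-5-[(3R,4S)-3,4-dihydroxy-3-methyl-5-(tosyloxy)pentyl]-2-hydroxy-1,4a-dimethyl-6-methylidenedecahydronaphthalene-1-carboxylate | C=C1CC[C@@H]2[C@](C)(CC[C@@H](O)[C@]2(C)C(=O)OC)[C@H]1CC[C@@](C)(O)[C@@H](O)COS(=O)(=O)c1ccc(C)cc1 | intermediate (not isolated)
28 | methyl (1R,2R,4aR,5S,8aR)-2-hydroxy-5-{(3R)-3-hydroxy-3-[(2S)-oxiran-2-yl]butyl}-1,4a-dimethyl-6-methylidenedecahydronaphthalene-1-carboxylate | C=C1CC[C@@H]2[C@](C)(CC[C@@H](O)[C@]2(C)C(=O)OC)[C@H]1CC[C@@](C)(O)[C@@H]1CO1 | intermediate (not isolated)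
29 | methyl (1R,2R,4aR,5S,8aR)-2-hydroxy-5-{2-[(2R,3R)-3-(hydroxymethyl)-2-methyloxiran-2-yl]ethyl}-1,4a-dimethyl-6-methylidenedecahydronaphthalene-1-carboxylate | C=C1CC[C@@H]2[C@](C)(CC[C@@H](O)[C@]2(C)C(=O)OC)[C@H]1CC[C@@]1(C)O[C@@H]1CO | intermediate
30 | methyl (1R,2R,4aR,5S,8aR)-5-{2-[(2R,3S)-3-formyl-2-methyloxiran-2-yl]ethyl}-2-hydroxy-1,4a-dimethyl-6-methylidenedecahydronaphthalene-1-carboxylate | C=C1CC[C@@H]2[C@](C)(CC[C@@H](O)[C@]2(C)C(=O)OC)[C@H]1CC[C@@]1(C)O[C@@H]1C=O | intermediate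
31 | methyl (1R,2R,4aR,5S,8aR)-2-acetoxy-5-{2-[(2R,3S)-3-formyl-2-methyloxiran-2-yl]ethyl}-1,4a-dimethyl-6-methylidenedecahydronaphthalene-1-carboxylate | C=C1CC[C@@H]2[C@](C)(CC[C@@H](OC(C)=O)[C@]2(C)C(=O)OC)[C@H]1CC[C@@]1(C)O[C@@H]1C=O | target

## Step count and risks

Total step count: 22. Longest linear sequence: 21 steps (steps 1–7 and 9–22, from (R)-limonene); step 8 is the single side-branch step.

**Step 14 (cycloaddition).** The diene terminus C10 carries an inside methyl group, which slows the reaction, and the trans ring fusion depends on the ester-endo preference, which is only moderate in thermal decatrienoate cyclisations. Only the (8E,10E) isomer of 19 can cyclise. The fallback replaces thermal activation of the diene by Lewis-acid activation of the dienophile. It sets out from 18: i-Pr3SiOTf/Et3N gives the bulkier, Lewis-acid-tolerant methyl (2E,7S,8E,10E)-7-{(3R)-3-[(4S)-2,2-dimethyl-1,3-dioxolan-4-yl]-3-hydroxybutyl}-8-methyl-6-methylidene-11-[(triisopropylsilyl)oxy]undeca-2,8,10-trienoate F1, leaving the hindered tertiary alcohol free. Me2AlCl (2.2 equiv, CH2Cl2, −40 → 0 °C) first ties up that alcohol as its aluminium alkoxide and then coordinates the enoate, which enforces the ester-endo chair at low temperature. This gives methyl (1S,2R,4aS,5S,8aS)-5-{(3R)-3-[(4S)-2,2-dimethyl-1,3-dioxolan-4-yl]-3-hydroxybutyl}-4a-methyl-6-methylidene-2-[(triisopropylsilyl)oxy]-1,2,4a,5,6,7,8,8a-octahydronaphthalene-1-carboxylate F2. Bu4NF then returns the route at 21.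

**Step 10 (C13 configuration).** The route needs the chelated transition state. If the dioxolane oxygen chelates poorly and polar Felkin–Anh attack dominates, the C13 epimer forms. The fallback keeps the same facial bias but exchanges the two carbon nucleophiles. It sets out from 13 and 11: MeMgBr converts 13 into 1-[(4S)-2,2-dimethyl-1,3-dioxolan-4-yl]ethan-1-one F3. The alkyllithium 14, generated from 11 as in step 9, is then added to F3 at −78 °C in THF. Because methyl and the C12 chain have swapped roles, non-chelated attack now gives the (13R) alcohol, and the route is rejoined at 16.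

**Step 20 (epoxide transposition).** The one-pot sequence needs clean mono-sulfonylation of a tetraol and a Payne equilibrium that must outrun methoxide opening of the terminal epoxide. The fallback closes the 13,14-epoxide directly and irreversibly. It sets out from 26:
- t-BuMe2SiCl/imidazole (DMF, 0 °C) silylates only the primary hydroxyl, giving methyl (1R,2R,4aR,5S,8aR)-5-[(3R,4S)-5-{[tert-butyl(dimethyl)silyl]oxy}-3,4-dihydroxy-3-methylpentyl]-2-hydroxy-1,4a-dimethyl-6-methylidenedecahydronaphthalene-1-carboxylate F4.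
- MsCl/Et3N (−30 °C) sulfonylates the secondary 14-OH, giving methyl (1R,2R,4aR,5S,8aR)-5-[(3R,4S)-5-{[tert-butyl(dimethyl)silyl]oxy}-3-hydroxy-3-methyl-4-[(methylsulfonyl)oxy]pentyl]-2-hydroxy-1,4a-dimethyl-6-methylidenedecahydronaphthalene-1-carboxylate F5. The axial, neopentylic 3α-OH and the tertiary 13-OH are much slower.
- K2CO3/MeOH lets O13 displace the mesylate with inversion at C14, giving methyl (1R,2R,4aR,5S,8aR)-5-{2-[(2R,3R)-3-({[tert-butyl(dimethyl)silyl]oxy}methyl)-2-methyloxiran-2-yl]ethyl}-2-hydroxy-1,4a-dimethyl-6-methylidenedecahydronaphthalene-1-carboxylate F6.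
- Bu4NF then returns the route at 29.

Further compounds
F1 | step 14 | methyl (2E,7S,8E,10E)-7-{(3R)-3-[(4S)-2,2-dimethyl-1,3-dioxolan-4-yl]-3-hydroxybutyl}-8-methyl-6-methylidene-11-[(triisopropylsilyl)oxy]undeca-2,8,10-trienoate | CC(C)[Si](C(C)C)(C(C)C)O/C=C/C=C(\C)[C@@H](CC[C@@](C)(O)[C@@H]1COC(C)(C)O1)C(=C)CC/C=C/C(=O)OC
F2 | step 14 | methyl (1S,2R,4aS,5S,8aS)-5-{(3R)-3-[(4S)-2,2-dimethyl-1,3-dioxolan-4-yl]-3-hydroxybutyl}-4a-methyl-6-methylidene-2-[(triisopropylsilyl)oxy]-1,2,4a,5,6,7,8,8a-octahydronaphthalene-1-carboxylate | C=C1CC[C@@H]2[C@](C)(C=C[C@@H](O[Si](C(C)C)(C(C)C)C(C)C)[C@H]2C(=O)OC)[C@H]1CC[C@@](C)(O)[C@@H]1COC(C)(C)O1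
F3 | step 10 | 1-[(4S)-2,2-dimethyl-1,3-dioxolan-4-yl]ethan-1-one | CC(=O)[C@@H]1COC(C)(C)O1
F4 | step 20 | methyl (1R,2R,4aR,5S,8aR)-5-[(3R,4S)-5-{[tert-butyl(dimethyl)silyl]oxy}-3,4-dihydroxy-3-methylpentyl]-2-hydroxy-1,4a-dimethyl-6-methylidenedecahydronaphthalene-1-carboxylate | C=C1CC[C@@H]2[C@](C)(CC[C@@H](O)[C@]2(C)C(=O)OC)[C@H]1CC[C@@](C)(O)[C@@H](O)CO[Si](C)(C)C(C)(C)C
F5 | step 20 | methyl (1R,2R,4aR,5S,8aR)-5-[(3R,4S)-5-{[tert-butyl(dimethyl)silyl]oxy}-3-hydroxy-3-methyl-4-[(methylsulfonyl)oxy]pentyl]-2-hydroxy-1,4a-dimethyl-6-methylidenedecahydronaphthalene-1-carboxylate | C=C1CC[C@@H]2[C@](C)(CC[C@@H](O)[C@]2(C)C(=O)OC)[C@H]1CC[C@@](C)(O)[C@@H](OS(C)(=O)=O)CO[Si](C)(C)C(C)(C)C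
F6 | step 20 | methyl (1R,2R,4aR,5S,8aR)-5-{2-[(2R,3R)-3-({[tert-butyl(dimethyl)silyl]oxy}methyl)-2-methyloxiran-2-yl]ethyl}-2-hydroxy-1,4a-dimethyl-6-methylidenedecahydronaphthalene-1-carboxylate | C=C1CC[C@@H]2[C@](C)(CC[C@@H](O)[C@]2(C)C(=O)OC)[C@H]1CC[C@@]1(C)O[C@@H]1CO[Si](C)(C)C(C)(C)C
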